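**Assumptions.** Gibberellic acid (GA3, a bulk fermentation product) is taken as the cheap commercial chiral starting material. Atom numbers and α/β descriptors follow the usual gibberellin drawing: C19 and C20 are α, C18 is β, H‑5 and H‑9 are β. The target is 2β‑hydroxy‑GA44.

## Retrosynthetic overview
1. GA98 (10) comes from its allyl ester 9 by Pd deallylation. Ester 9 comes from 3β‑hydroxy‑2‑oxo‑GA44 allyl ester 8 by one SmI2 operation that removes the 3‑OH and reduces C2=O to the equatorial alcohol.
2. Compound 8 is disconnected at C10–C20. A light‑driven 6‑exo addition of the C19 acyloxymethyl radical (from chloromethyl ester 7) to C10 of a 1(10)‑en‑2‑one forms the δ‑lactone and the quaternary C10 together.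
3. Ester 7 comes from enone acid 5. Acid 5 comes from the 2α,3β‑diol acid 4 by allylic oxidation. Acid 4 comes from GA3 allyl ester 3 by the base‑induced 19,10→19,2 lactone shift followed by saponification.
4. Ring order: carbocycles A–D and C4, C5, C6, C8, C9 and C13 come intact from GA3. The γ‑lactone is opened in step 2. The δ‑lactone, formed in step 5, is the only ring built.

## Route

**Step 1**
Reactants: 1 gibberellic acid (GA3); 2 allyl bromide
Product: 3 GA3 allyl ester (7‑allyl ester; 19,10‑γ‑lactone, Δ1, 3β‑OH, 13‑OH and Δ16 unchanged)
Conditions: allyl bromide (1.3 equiv), KHCO3, DMF, 23 °C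
Reagents that add atoms: allyl bromide, C=CCBr
Why: Carboxylate SN2 alkylation touches only the free C7 acid, because C19 is locked in the lactone, and no stereocenter is involved.

**Step 2**
Reactants: 3 GA3 allyl ester
Product: 4 7‑allyl hydrogen 2α,3β,13‑trihydroxy‑20‑norgibberella‑1(10),16‑diene‑7,19‑dioate (free 4α‑CO2H, 4β‑CH3, 5β‑H, 9β‑H)
Conditions: 0.5 M aq KOH (4 equiv), THF, 23 °C; then cold citric acid to pH 4, EtOAc, used at once
Reagents that add atoms: water (as hydroxide), O
Why: This is the allylic lactone rearrangement of GA3 (3‑alkoxide‑assisted anti‑SN2′, then re‑closure of the 4α‑carboxylate on C2, which it can reach only from the α face) followed by saponification of the 19,2‑lactone; the very hindered C7 ester survives, and C10 is deliberately flattened for re‑setting in step 5.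

**Step 3**
Reactants: 4
Product: 5 7‑allyl hydrogen 3β,13‑dihydroxy‑2‑oxo‑20‑norgibberella‑1(10),16‑diene‑7,19‑dioate (7‑allyl ester of the natural "GA8‑catabolite" enone acid)
Conditions: activated MnO2 (25 equiv), acetone, 23 °C
Reagents that add atoms: none
Why: MnO2 allylic oxidation takes only the secondary allylic 2‑OH, since the 3‑OH is non‑allylic and neopentyl and the 13‑OH is tertiary, and the open enone‑acid array is the stable form known from gibberellin catabolites.

**Step 4**
Reactants: 5; 6 chloromethyl chlorosulfate
Product: 7 7‑allyl 19‑chloromethyl 3β,13‑dihydroxy‑2‑oxo‑20‑norgibberella‑1(10),16‑diene‑7,19‑dioate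
Conditions: ClCH2OSO2Cl (1.3 equiv), NaHCO3, n‑Bu4NHSO4, CH2Cl2/H2O, 0→23 °C
Reagents that add atoms: chloromethyl chlorosulfate, ClCOS(=O)(=O)Cl
Why: Phase‑transfer O‑chloromethylation of a carboxylate works on hindered acids because the bond forms at the reagent carbon, and the bicarbonate medium is too weak to enolise the enone γ‑positions (C5, C9) or the α‑ketol.

**Step 5 (key step)**
Reactants: 7
Product: 8 3β‑hydroxy‑2‑oxo‑GA44 allyl ester (allyl 3β,13‑dihydroxy‑2‑oxogibberell‑16‑ene‑7,19‑dioate 19,20‑δ‑lactone; new quaternary C10 with 10α‑CH2O)
Conditions: potassium indole‑1‑carbodithioate (20 mol %), 2,6‑lutidine (1.5 equiv), γ‑terpinene (1.5 equiv, syringe pump over 10 h), degassed MeCN (5 mM), 465 nm LEDs, 50 °C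
Reagents that add atoms: none (H only, from γ‑terpinene)
Why: Proposed new method: photochemical acyloxymethyl‑radical conjugate lactonisation, in which the soft dithiocarbamate anion displaces chloride from the highly SN2‑active O–CH2–Cl group and the resulting S‑(acyloxymethyl) dithiocarbamate absorbs blue light and homolyses its weak C–S bond to give the nucleophilic RCO2CH2• radical; the 4α‑carboxyl holds this radical under the α‑lobe of C10, so it adds 6‑exo‑trig to the enone β‑carbon (polarity‑matched, irreversible, giving a C1 α‑keto radical with no β‑H to lose), and C10–C20, the δ‑lactone and the quaternary centre therefore form together and only from the α face, giving the natural trans A/B fusion; the C1 radical takes H from γ‑terpinene and the terpinenyl radical reduces the dithiocarbamyl radical back to the catalyst anion, with lutidine taking up the HCl; the usual weakness of ester tethers (slow Z→E ester rotation, about 10^4 s⁻¹) is handled because recombination and degenerate group transfer with the dithiocarbamate park the radical in a dormant pool and the only H donor is kept very dilute in a warm polar medium; the closest known reaction types are dithiocarbamate‑catalysed photochemical Giese additions of activated alkyl chlorides, xanthate‑transfer additions of acyloxymethyl radicals and tin‑hydride 6‑exo conjugate radical cyclisations, and what has not been shown is the use of a substrate's own carboxyl, as its chloromethyl ester, to annulate a δ‑lactone onto a β,β‑disubstituted enone.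

**Step 6**
Reactants: 8
Product: 9 GA98 allyl ester (2β,13‑dihydroxy, 3‑deoxy, 19,20‑δ‑lactone)
Conditions: SmI2 (2.5 equiv), THF/MeOH, −78 °C; then H2O (100 equiv) and SmI2 (2.5 equiv), 0 °C, 20 min
Reagents that add atoms: none (H only)
Why: SmI2 reduction of an α‑heterosubstituted ketone expels the axial 3β‑oxygen, which is aligned with the C2 ketyl π‑system, and the SmI2–H2O ketone reduction that follows places the bulky O–Sm(III) group in the equatorial exo (β) position of the 3‑oxabicyclo[3.3.1]nonane with protonation on the axial lobe, giving the thermodynamic 2β‑OH; limited equivalents spare the hindered lactone, the allyl ester and both alkenes.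

**Step 7**
Reactants: 9
Product: 10 gibberellin A98
Conditions: Pd(PPh3)4 (5 mol %), morpholine (5 equiv), THF, 23 °C; work‑up at pH 3
Reagents that add atoms: none
Why: Tsuji–Trost deallylation frees the C7 acid under neutral conditions that leave the δ‑lactone, the tertiary allylic 13‑OH, the 16‑ene and all stereocenters untouched.

**Stereocenter ledger.** C4, C5, C6, C8, C9 and C13 are bought in GA3 and are never exposed to enolising conditions stronger than bicarbonate or lutidine once the enone exists. C10 is set in step 5 by the C4 tether. C2 is set in step 6 by substrate control.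

## Compound list
1 | Gibberellic acid (GA3) | C=C1C[C@]23C[C@@]1(O)CC[C@H]2[C@@]12C=C[C@H](O)[C@@](C)(C(=O)O1)[C@H]2[C@@H]3C(=O)O | starting material
2 | Allyl bromide | C=CCBr | starting material
3 | GA3 allyl ester | C=C1C[C@]23C[C@@]1(O)CC[C@H]2[C@@]12C=C[C@H](O)[C@@](C)(C(=O)O1)[C@H]2[C@@H]3C(=O)OCC=C | intermediate
4 | 7‑Allyl hydrogen 2α,3β,13‑trihydroxy‑20‑norgibberella‑1(10),16‑diene‑7,19‑dioate | C=C1C[C@]23C[C@@]1(O)CC[C@H]2C1=C[C@@H](O)[C@H](O)[C@@](C)(C(=O)O)[C@H]1[C@@H]3C(=O)OCC=C | intermediate
5 | 7‑Allyl hydrogen 3β,13‑dihydroxy‑2‑oxo‑20‑norgibberella‑1(10),16‑diene‑7,19‑dioate | C=C1C[C@]23C[C@@]1(O)CC[C@H]2C1=CC(=O)[C@H](O)[C@@](C)(C(=O)O)[C@H]1[C@@H]3C(=O)OCC=C | intermediate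
6 | Chloromethyl chlorosulfate | ClCOS(=O)(=O)Cl | starting material
7 | 7‑Allyl 19‑chloromethyl 3β,13‑dihydroxy‑2‑oxo‑20‑norgibberella‑1(10),16‑diene‑7,19‑dioate | C=C1C[C@]23C[C@@]1(O)CC[C@H]2C1=CC(=O)[C@H](O)[C@@](C)(C(=O)OCCl)[C@H]1[C@@H]3C(=O)OCC=C | intermediate
8 | 3β‑Hydroxy‑2‑oxo‑GA44 allyl ester (19,20‑δ‑lactone) | C=C1C[C@]23C[C@@]1(O)CC[C@H]2[C@]12COC(=O)[C@](C)([C@@H](O)C(=O)C1)[C@H]2[C@@H]3C(=O)OCC=C | intermediate
9 | GA98 allyl ester | C=C1C[C@]23C[C@@]1(O)CC[C@H]2[C@]12COC(=O)[C@](C)(C[C@@H](O)C1)[C@H]2[C@@H]3C(=O)OCC=C | intermediate
10 | Gibberellin A98 | C=C1C[C@]23C[C@@]1(O)CC[C@H]2[C@]12COC(=O)[C@](C)(C[C@@H](O)C1)[C@H]2[C@@H]3C(=O)O | target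

## Totals and risks
**Total steps:** 7. **Longest linear sequence:** 7 (from GA3).

**Steps most likely to fail**

1. **Step 5 (proposed new step).**
   - Risk: premature reduction of the radical to the 19‑methyl ester if the E‑rotamer cyclisation is too slow.
   - Fallback (known chemistry): use the established tethered carbenoid homologation of C19 to C20 gibberellins.
     - Protect the diol of 4, then convert the 19‑acid to the acid chloride and then the diazomethyl ketone.
     - Carry out Cu‑catalysed intramolecular cyclopropanation of the Δ1(10) alkene; the tether enforces α‑face delivery.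
     - Cleave the C1–C20 bond with Li/NH3 to give the bridged cyclopentanone.
     - Perform α‑oxygenation and oxidative C19–C20 cleavage, reduce C20 to CH2OH and lactonise.
     - Unmask and oxidise C2 to rejoin the route at the 2‑ketone.
2. **Step 6.**
   - Risk: formation of the 2,3‑diol instead of deoxygenation, the 2α epimer, or lactone over‑reduction.
   - Fallback: separate the events and set C2 by inversion.
     - Acetylate the 3‑OH and use SmI2 (2 equiv, −78 °C) for deoxygenation only.
     - Reduce with K‑Selectride from the open β face to give the 2α‑ol.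
     - Invert by Mitsunobu reaction (4‑nitrobenzoic acid, DIAD, PPh3; attack from the unhindered β face), then methanolyse the ester.
3. **Step 3, together with the handling of 4.**
   - Risk: relactonisation of the 2α‑hydroxy acid, glycol cleavage, or loss of the polar acid on MnO2.
   - Fallback: avoid the hydroxy acid altogether by changing the order of steps to 2→4→3. Quench the saponification directly under phase transfer with chloromethyl chlorosulfate to give the 19‑chloromethyl ester diol. Then oxidise this neutral diester at C2 to reach 7.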